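The 19-membered ansa ring is disconnected at the anilide bond N–C20; C20 sits on the benzene ring meta to both the C18 phenol and C16, the carbon that carries the C15 carbinol, so the cut leaves an aryl bromide and a primary amide. A single copper-catalysed intramolecular N-arylation joins these termini and closes the macrolactam without creating or disturbing a stereocentre. Its substrate is the fully silylated open chain: a (2E)-2-methylalk-2-enamide at C1 and a 3-bromo-5-silyloxyphenyl carbinol at C15, built by alkenylzinc addition of a C8–C21 aryl alkyne to a C1–C7 α-methoxy aldehyde. Once the aryl bromide is present, no organolithium or Grignard reagent more reactive than an acetylide is used.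

Key step: step 22

Remark: ansamycin numbering of the target is used for every intermediate (C1 = lactam carbonyl, C15 = benzylic carbinol, C16–C21 = arene, nitrogen on C20, phenol on C18).
Remark: the cyclisation substrate 27 and the macrolactam 28 carry the target configuration 6S,7S,10S,11R,12S,14S,15R and both E alkenes; the ring formed (N, C1–C15, C16, C21, C20) is 19-membered. Three grades of silyl ether are used (TES on O7, TBS on O11 and O15, TIPS on O18) so that O7 alone can be freed after ring closure.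
Abbreviations: Ar = 3-bromo-5-[(triisopropylsilyl)oxy]phenyl; TBS = tert-butyldimethylsilyl; TES = triethylsilyl; TIPS = triisopropylsilyl; TBDPS = tert-butyldiphenylsilyl; DMP = Dess–Martin periodinane.

**Western fragment (C8–C21)**

Step 1
Reactants: 1 3-bromo-5-hydroxybenzaldehyde
Product: 2 3-bromo-5-[(triisopropylsilyl)oxy]benzaldehyde
Conditions: TIPSCl, imidazole, DMF, 23 °C
Reagents that add atoms: triisopropylsilyl chloride, CC(C)[Si](Cl)(C(C)C)C(C)C
Why: Imidazole-promoted O-silylation of the phenol; the bulky aryl TIPS ether is the phenol protection most likely to survive the basic steps up to and including the carbonate-mediated ring closure.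

Step 2
Reactants: 2 3-bromo-5-[(triisopropylsilyl)oxy]benzaldehyde; 3 (R)-4-benzyl-3-propionyloxazolidin-2-one
Product: 5 (R)-4-benzyl-3-[(2R,3R)-3-Ar-3-hydroxy-2-methylpropanoyl]oxazolidin-2-one, via Z-dibutylboron enolate 4 (not isolated)
Conditions: Bu2BOTf, i-Pr2NEt, CH2Cl2, 0 °C; then 2, −78 to 0 °C; pH 7 buffer, MeOH, H2O2
Reagents that add atoms: none
Why: Evans syn aldol reaction in which the Z boron enolate reacts through a closed Zimmerman–Traxler chair on the face away from the benzyl group, setting the C14 methyl and C15 hydroxyl syn with the (2R,3R) configuration that maps onto 14S,15R of the target.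

Step 3
Reactants: 5 (R)-4-benzyl-3-[(2R,3R)-3-Ar-3-hydroxy-2-methylpropanoyl]oxazolidin-2-one
Product: 6 (R)-4-benzyl-3-[(2R,3R)-3-Ar-3-(TBSO)-2-methylpropanoyl]oxazolidin-2-one
Conditions: TBSOTf, 2,6-lutidine, CH2Cl2, 0 °C
Reagents that add atoms: tert-butyldimethylsilyl triflate, CC(C)(C)[Si](C)(C)OS(=O)(=O)C(F)(F)F
Why: Silylation of the benzylic aldol hydroxyl with the silyl triflate blocks retro-aldol cleavage and installs the O15 protecting group carried to the end.

Step 4
Reactants: 6 (R)-4-benzyl-3-[(2R,3R)-3-Ar-3-(TBSO)-2-methylpropanoyl]oxazolidin-2-one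
Product: 7 (2S,3R)-3-Ar-3-(TBSO)-2-methylpropan-1-ol
Conditions: LiBH4, MeOH, THF, 0 °C
Reagents that add atoms: none
Why: Reductive cleavage of the N-acyloxazolidinone by hydride attack at the exocyclic carbonyl releases the C13 primary alcohol and the auxiliary without touching the aryl bromide or the silyl ethers.

Step 5
Reactants: 7 (2S,3R)-3-Ar-3-(TBSO)-2-methylpropan-1-ol
Product: 8 (2R,3R)-3-Ar-3-(TBSO)-2-methylpropanal
Conditions: DMP, NaHCO3, CH2Cl2, 0 to 23 °C
Reagents that add atoms: none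
Why: Dess–Martin oxidation under buffered, non-epimerising conditions gives the α-methyl aldehyde, which is used at once.

Step 6
Reactants: 8 (2R,3R)-3-Ar-3-(TBSO)-2-methylpropanal
Product: 9 (3S,4R)-4-Ar-4-(TBSO)-1-methoxy-3-methylbut-1-ene (E/Z mixture)
Conditions: Ph3P(CH2OMe)Cl, KN(SiMe3)2, THF, 0 °C; then 8, −78 to 0 °C
Reagents that add atoms: (methoxymethyl)triphenylphosphonium chloride, COC[P+](c1ccccc1)(c1ccccc1)c1ccccc1.[Cl-]
Why: Wittig olefination with the methoxymethylene ylide, generated by an amide base that cannot exchange the aryl bromide, adds C12 as an enol ether at low temperature without epimerising C14.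

Step 7
Reactants: 9 (3S,4R)-4-Ar-4-(TBSO)-1-methoxy-3-methylbut-1-ene
Product: 10 (3S,4R)-4-Ar-4-(TBSO)-3-methylbutanal
Conditions: Hg(OAc)2, THF/H2O, 0 °C; then aqueous KI
Reagents that add atoms: water, O
Why: Mercury-assisted enol ether hydrolysis (oxymercuration, loss of methanol, iodide-induced demercuration) unveils the one-carbon-homologated C12 aldehyde at neutral pH, sparing the benzylic TBS and aryl TIPS ethers.

Step 8
Reactants: 10 (3S,4R)-4-Ar-4-(TBSO)-3-methylbutanal
Product: 11 (2E,4S,6S,7R)-7-Ar-7-(TBSO)-6-methylhept-2-en-4-ol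
Conditions: propyne, Cy2BH, toluene, 0 °C; Et2Zn, −78 °C; (+)-3-exo-morpholinoisoborneol (5 mol %); then 10, −30 to 0 °C
Reagents that add atoms: propyne, CC#C
Why: Catalytic asymmetric alkenylzinc addition to an aldehyde, in which hydroboration of propyne and boron-to-zinc exchange give an (E)-propenylzinc that the amino alcohol ligand (the enantiomer expected to direct transfer to the Re face) adds to C12 to set 12S, any C12 epimer being removed by the matched epoxidation that follows.

Step 9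
Reactants: 11 (2E,4S,6S,7R)-7-Ar-7-(TBSO)-6-methylhept-2-en-4-ol
Product: 12 (1S,3S,4R)-4-Ar-4-(TBSO)-3-methyl-1-[(2S,3S)-3-methyloxiran-2-yl]butan-1-ol
Conditions: Ti(OiPr)4, L-(+)-diisopropyl tartrate, t-BuOOH, 4 Å molecular sieves, CH2Cl2, −20 °C
Reagents that add atoms: tert-butyl hydroperoxide, CC(C)(C)OO
Why: Sharpless asymmetric epoxidation of a secondary (E)-allylic alcohol in its matched, fast-reacting sense, the titanium tartrate delivering oxygen to the face that gives the erythro (11,12-anti) epoxy alcohol and so fixing C11 and the epoxide carbon C10.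

Step 10
Reactants: 12 (1S,3S,4R)-4-Ar-4-(TBSO)-3-methyl-1-[(2S,3S)-3-methyloxiran-2-yl]butan-1-ol
Product: 13 (2R,3S)-2-[(1S,3S,4R)-4-Ar-4-(TBSO)-1-methoxy-3-methylbutyl]-3-methyloxirane
Conditions: NaH, MeI, THF, 0 to 23 °C
Reagents that add atoms: iodomethane, CI
Why: Williamson O-methylation of the C12 alkoxide in an aprotic solvent, where methylation outruns Payne rearrangement, installs the C12 methyl ether (the change of descriptor at the oxirane carbon is a priority effect only).

Step 11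
Reactants: 13 (2R,3S)-2-[(1S,3S,4R)-4-Ar-4-(TBSO)-1-methoxy-3-methylbutyl]-3-methyloxirane
Product: 14 (4S,5R,6S,8S,9R)-9-Ar-9-(TBSO)-6-methoxy-4,8-dimethylnon-2-yn-5-ol
Conditions: MeC≡CLi, BF3·OEt2, THF, −78 °C
Reagents that add atoms: 1-propynyllithium, [Li]C#CC
Why: BF3-promoted alkynylation of an epoxide (Yamaguchi-type opening) in which the acetylide attacks C10, the methyl-bearing carbon remote from the electron-withdrawing C12 methoxy group, with inversion, setting 10S (10,11-syn), freeing the C11 carbinol and installing the C8–C9 alkyne with its C8 methyl.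

Step 12
Reactants: 14 (4S,5R,6S,8S,9R)-9-Ar-9-(TBSO)-6-methoxy-4,8-dimethylnon-2-yn-5-ol
Product: 15 (4S,5R,6S,8S,9R)-9-Ar-5,9-bis(TBSO)-6-methoxy-4,8-dimethylnon-2-yne (western fragment)
Conditions: TBSOTf, 2,6-lutidine, CH2Cl2, −78 to 0 °C
Reagents that add atoms: tert-butyldimethylsilyl triflate, CC(C)(C)[Si](C)(C)OS(=O)(=O)C(F)(F)F
Why: Silylation of the hindered C11 hydroxyl with the silyl triflate removes the only acidic proton before hydrozirconation.

**Eastern fragment (C1–C7)**

Step 13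
Reactants: 16 (S)-5-(hydroxymethyl)dihydrofuran-2(3H)-one
Product: 17 (S)-5-[(TBDPSO)methyl]dihydrofuran-2(3H)-one
Conditions: TBDPSCl, imidazole, DMF, 23 °C
Reagents that add atoms: tert-butyldiphenylsilyl chloride, CC(C)(C)[Si](Cl)(c1ccccc1)c1ccccc1
Why: Silylation of the primary alcohol (future C7) with a group that resists hydride reduction, ylide and methylation conditions and does not migrate.

Step 14
Reactants: 17 (S)-5-[(TBDPSO)methyl]dihydrofuran-2(3H)-one
Product: 18 (5S)-5-[(TBDPSO)methyl]tetrahydrofuran-2-ol (anomer mixture)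
Conditions: i-Bu2AlH, CH2Cl2, −78 °C; aqueous potassium sodium tartrate
Reagents that add atoms: none
Why: Partial reduction of the γ-lactone stops at the lactol because the tetrahedral aluminate is stable at −78 °C.

Step 15
Reactants: 18 (5S)-5-[(TBDPSO)methyl]tetrahydrofuran-2-ol
Product: 19 methyl (S,E)-7-(TBDPSO)-6-hydroxy-2-methylhept-2-enoate
Conditions: Ph3P=C(Me)CO2Me, toluene, 80 °C
Reagents that add atoms: methyl 2-(triphenylphosphoranylidene)propanoate, COC(=O)C(C)=P(c1ccccc1)(c1ccccc1)c1ccccc1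
Why: Wittig olefination of the open-chain aldehyde form of the lactol with a stabilised α-branched ylide gives the (E)-trisubstituted enoate (C1–C3) and frees the C6 hydroxyl.

Step 16
Reactants: 19 methyl (S,E)-7-(TBDPSO)-6-hydroxy-2-methylhept-2-enoate
Product: 20 methyl (S,E)-7-(TBDPSO)-6-methoxy-2-methylhept-2-enoate
Conditions: Me3OBF4, 1,8-bis(dimethylamino)naphthalene, CH2Cl2, 23 °C
Reagents that add atoms: trimethyloxonium tetrafluoroborate, C[O+](C)C.F[B-](F)(F)F
Why: O-Methylation by an oxonium salt with a non-nucleophilic base keeps the alcohol un-ionised, so neither oxa-Michael cyclisation onto the enoate nor silyl migration can compete.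

Step 17
Reactants: 20 methyl (S,E)-7-(TBDPSO)-6-methoxy-2-methylhept-2-enoate
Product: 21 methyl (S,E)-7-hydroxy-6-methoxy-2-methylhept-2-enoate
Conditions: HF·pyridine, pyridine, THF, 0 to 23 °C
Reagents that add atoms: none
Why: Fluoride-mediated desilylation under buffered conditions frees the primary C7 alcohol without affecting the enoate or the methyl ether.

Step 18
Reactants: 21 methyl (S,E)-7-hydroxy-6-methoxy-2-methylhept-2-enoate
Product: 22 methyl (S,E)-6-methoxy-2-methyl-7-oxohept-2-enoate (eastern fragment)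
Conditions: DMP, NaHCO3, CH2Cl2, 0 °C
Reagents that add atoms: none
Why: Dess–Martin oxidation gives the configurationally labile α-methoxy aldehyde under mild buffered conditions for immediate use.

**Fragment union, ring closure and endgame**

Step 19
Reactants: 15 (4S,5R,6S,8S,9R)-9-Ar-5,9-bis(TBSO)-6-methoxy-4,8-dimethylnon-2-yne; 22 methyl (S,E)-6-methoxy-2-methyl-7-oxohept-2-enoate
Product: 25 methyl (2E,6S,7S,8E,10S,11R,12S,14S,15R)-15-Ar-11,15-bis(TBSO)-7-hydroxy-6,12-dimethoxy-2,8,10,14-tetramethylpentadeca-2,8-dienoate, via C8 alkenylzirconocene chloride 23 (not isolated), via alkenyl(methyl)zinc 24 (not isolated)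
Conditions: Cp2Zr(H)Cl, THF, 40 °C; solvent switch to toluene; Me2Zn, −65 °C; then 22, −65 to 0 °C
Reagents that add atoms: none
Why: Hydrozirconation of the methyl alkyne (syn addition, zirconium on the less hindered C8) followed by zirconium-to-zinc exchange and alkenylzinc addition to the aldehyde, where zinc chelation between the C6 methoxy and the carbonyl oxygen directs attack anti to the C5 chain (Cram-chelate model) to set 7S (6,7-syn) and the 8E alkene while the ester and aryl bromide are inert.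

Step 20
Reactants: 25 methyl (2E,6S,7S,8E,10S,11R,12S,14S,15R)-15-Ar-11,15-bis(TBSO)-7-hydroxy-6,12-dimethoxy-2,8,10,14-tetramethylpentadeca-2,8-dienoate
Product: 26 methyl (2E,6S,7S,8E,10S,11R,12S,14S,15R)-15-Ar-11,15-bis(TBSO)-7-(TESO)-6,12-dimethoxy-2,8,10,14-tetramethylpentadeca-2,8-dienoate
Conditions: TESOTf, 2,6-lutidine, CH2Cl2, −78 °C
Reagents that add atoms: triethylsilyl triflate, CC[Si](CC)(CC)OS(=O)(=O)C(F)(F)F
Why: Silylation of the allylic C7 alcohol with the reactive triflate; TES is chosen because it alone can later be removed beside the TBS and aryl TIPS ethers.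

Step 21
Reactants: 26 methyl (2E,6S,7S,8E,10S,11R,12S,14S,15R)-15-Ar-11,15-bis(TBSO)-7-(TESO)-6,12-dimethoxy-2,8,10,14-tetramethylpentadeca-2,8-dienoate
Product: 27 (2E,6S,7S,8E,10S,11R,12S,14S,15R)-15-Ar-11,15-bis(TBSO)-7-(TESO)-6,12-dimethoxy-2,8,10,14-tetramethylpentadeca-2,8-dienamide (cyclisation substrate)
Conditions: Me3Al, NH4Cl, toluene, 50 °C
Reagents that add atoms: ammonium chloride, [NH4+].[Cl-]
Why: Aluminium-amide aminolysis of a methyl ester, in which MeAl(Cl)NH2 formed from Me3Al and NH4Cl converts the hindered conjugated ester directly into the primary amide under non-basic conditions that spare all four silyl ethers and the aryl bromide.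

Step 22
Reactants: 27 (2E,6S,7S,8E,10S,11R,12S,14S,15R)-15-Ar-11,15-bis(TBSO)-7-(TESO)-6,12-dimethoxy-2,8,10,14-tetramethylpentadeca-2,8-dienamide
Product: 28 7-O-TES-11,15-di-O-TBS-18-O-TIPS macrolactam (19-membered, N–C20 closed)
Conditions: CuI (0.5 equiv), N,N'-dimethylethylenediamine, K2CO3, toluene, 100 °C, 2 mM, slow addition of 27
Reagents that add atoms: none
Why: The diamine-ligated CuI binds the primary amide, K2CO3 removes an N–H proton to give a monovalent copper amidate, the C20–Br bond adds oxidatively to copper, and reductive elimination from the trivalent copper aryl amidate forms N–C20 and returns the catalyst. The closest known reaction type is the Goldberg amidation of aryl halides in its diamine-accelerated catalytic form, which is established for intramolecular closure of macrolactams of this kind. The 19-membered ring is closed head to tail, the C1 amide nitrogen and the C20 arene carbon being the two ends of the open chain, and high dilution with slow addition favours this over oligomerisation. No stereocentre is formed, and the weak carbonate base leaves the 2E and 8E alkenes and all seven stereocentres untouched. The step needs N- over O-arylation and mono- over diarylation, which the substrate secures because every hydroxyl is silylated, no carbamate N–H is yet present, the amide is the only N–H nucleophile, and the product anilide is hindered and no aryl bromide remains in the same molecule.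

Step 23
Reactants: 28 7-O-TES-11,15-di-O-TBS-18-O-TIPS macrolactam
Product: 29 11,15-di-O-TBS-18-O-TIPS macrolactam with free 7-OH
Conditions: pyridinium p-toluenesulfonate, MeOH/CH2Cl2, 0 °C
Reagents that add atoms: none
Why: Acid-catalysed methanolysis removes the TES ether selectively because it is far more labile than the secondary TBS and aryl TIPS ethers.

Step 24
Reactants: 29 11,15-di-O-TBS-18-O-TIPS macrolactam with free 7-OH
Product: 31 7-O-carbamoyl-11,15-di-O-TBS-18-O-TIPS macrolactam, via N-trichloroacetyl carbamate 30 (not isolated)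
Conditions: Cl3CC(O)NCO, CH2Cl2, 0 °C; then neutral Al2O3, 23 °C
Reagents that add atoms: trichloroacetyl isocyanate, O=C=NC(=O)C(Cl)(Cl)Cl
Why: Carbamoylation of the only free hydroxyl by the highly electrophilic acyl isocyanate, followed by hydrolytic loss of the trichloroacetyl group on alumina, gives the primary carbamate, the anilide N–H being too weakly nucleophilic to compete.

Step 25
Reactants: 31 7-O-carbamoyl-11,15-di-O-TBS-18-O-TIPS macrolactam
Product: 32 CNP0309815.1 (target)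
Conditions: HF·pyridine, pyridine, THF, 0 to 23 °C
Reagents that add atoms: none
Why: Global fluoride-mediated desilylation, driven by Si–F bond formation, removes both TBS ethers and the aryl TIPS ether, while the carbamate, the lactam and the alkenes are stable to buffered HF.

**Compound list**

1 | 3-bromo-5-hydroxybenzaldehyde | O=Cc1cc(O)cc(Br)c1 | starting material
2 | 3-bromo-5-[(triisopropylsilyl)oxy]benzaldehyde | O=Cc1cc(O[Si](C(C)C)(C(C)C)C(C)C)cc(Br)c1 | intermediate
3 | (R)-4-benzyl-3-propionyloxazolidin-2-one | CCC(=O)N1[C@H](Cc2ccccc2)COC1=O | starting material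
4 | Z-dibutylboron enolate of 3 | C/C=C(\OB(CCCC)CCCC)N1[C@H](Cc2ccccc2)COC1=O | intermediate (not isolated)
5 | (R)-4-benzyl-3-[(2R,3R)-3-Ar-3-hydroxy-2-methylpropanoyl]oxazolidin-2-one | O=C([C@H](C)[C@@H](O)c1cc(O[Si](C(C)C)(C(C)C)C(C)C)cc(Br)c1)N1[C@H](Cc2ccccc2)COC1=O | intermediate
6 | (R)-4-benzyl-3-[(2R,3R)-3-Ar-3-(TBSO)-2-methylpropanoyl]oxazolidin-2-one | O=C([C@H](C)[C@@H](O[Si](C)(C)C(C)(C)C)c1cc(O[Si](C(C)C)(C(C)C)C(C)C)cc(Br)c1)N1[C@H](Cc2ccccc2)COC1=O | intermediate
7 | (2S,3R)-3-Ar-3-(TBSO)-2-methylpropan-1-ol | OC[C@H](C)[C@@H](O[Si](C)(C)C(C)(C)C)c1cc(O[Si](C(C)C)(C(C)C)C(C)C)cc(Br)c1 | intermediate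
8 | (2R,3R)-3-Ar-3-(TBSO)-2-methylpropanal | O=C[C@H](C)[C@@H](O[Si](C)(C)C(C)(C)C)c1cc(O[Si](C(C)C)(C(C)C)C(C)C)cc(Br)c1 | intermediate
9 | (3S,4R)-4-Ar-4-(TBSO)-1-methoxy-3-methylbut-1-ene (E/Z mixture) | COC=C[C@H](C)[C@@H](O[Si](C)(C)C(C)(C)C)c1cc(O[Si](C(C)C)(C(C)C)C(C)C)cc(Br)c1 | intermediate
10 | (3S,4R)-4-Ar-4-(TBSO)-3-methylbutanal | O=CC[C@H](C)[C@@H](O[Si](C)(C)C(C)(C)C)c1cc(O[Si](C(C)C)(C(C)C)C(C)C)cc(Br)c1 | intermediate
11 | (2E,4S,6S,7R)-7-Ar-7-(TBSO)-6-methylhept-2-en-4-ol | C/C=C/[C@@H](O)C[C@H](C)[C@@H](O[Si](C)(C)C(C)(C)C)c1cc(O[Si](C(C)C)(C(C)C)C(C)C)cc(Br)c1 | intermediate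
12 | (1S,3S,4R)-4-Ar-4-(TBSO)-3-methyl-1-[(2S,3S)-3-methyloxiran-2-yl]butan-1-ol | C[C@@H]1O[C@H]1[C@@H](O)C[C@H](C)[C@@H](O[Si](C)(C)C(C)(C)C)c1cc(O[Si](C(C)C)(C(C)C)C(C)C)cc(Br)c1 | intermediate
13 | (2R,3S)-2-[(1S,3S,4R)-4-Ar-4-(TBSO)-1-methoxy-3-methylbutyl]-3-methyloxirane | C[C@@H]1O[C@H]1[C@@H](OC)C[C@H](C)[C@@H](O[Si](C)(C)C(C)(C)C)c1cc(O[Si](C(C)C)(C(C)C)C(C)C)cc(Br)c1 | intermediate
14 | (4S,5R,6S,8S,9R)-9-Ar-9-(TBSO)-6-methoxy-4,8-dimethylnon-2-yn-5-ol | CC#C[C@H](C)[C@@H](O)[C@@H](OC)C[C@H](C)[C@@H](O[Si](C)(C)C(C)(C)C)c1cc(O[Si](C(C)C)(C(C)C)C(C)C)cc(Br)c1 | intermediate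
15 | (4S,5R,6S,8S,9R)-9-Ar-5,9-bis(TBSO)-6-methoxy-4,8-dimethylnon-2-yne | CC#C[C@H](C)[C@@H](O[Si](C)(C)C(C)(C)C)[C@@H](OC)C[C@H](C)[C@@H](O[Si](C)(C)C(C)(C)C)c1cc(O[Si](C(C)C)(C(C)C)C(C)C)cc(Br)c1 | intermediate
16 | (S)-5-(hydroxymethyl)dihydrofuran-2(3H)-one | O=C1CC[C@@H](CO)O1 | starting material
17 | (S)-5-[(TBDPSO)methyl]dihydrofuran-2(3H)-one | O=C1CC[C@@H](CO[Si](c2ccccc2)(c2ccccc2)C(C)(C)C)O1 | intermediate
18 | (5S)-5-[(TBDPSO)methyl]tetrahydrofuran-2-ol (anomer mixture) | OC1CC[C@@H](CO[Si](c2ccccc2)(c2ccccc2)C(C)(C)C)O1 | intermediate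
19 | methyl (S,E)-7-(TBDPSO)-6-hydroxy-2-methylhept-2-enoate | COC(=O)/C(C)=C/CC[C@H](O)CO[Si](c1ccccc1)(c1ccccc1)C(C)(C)C | intermediate
20 | methyl (S,E)-7-(TBDPSO)-6-methoxy-2-methylhept-2-enoate | COC(=O)/C(C)=C/CC[C@H](OC)CO[Si](c1ccccc1)(c1ccccc1)C(C)(C)C | intermediate
21 | methyl (S,E)-7-hydroxy-6-methoxy-2-methylhept-2-enoate | COC(=O)/C(C)=C/CC[C@H](OC)CO | intermediate
22 | methyl (S,E)-6-methoxy-2-methyl-7-oxohept-2-enoate | COC(=O)/C(C)=C/CC[C@H](OC)C=O | intermediate
23 | (E)-C8 alkenylzirconocene chloride from 15 | Cl[Zr](C1C=CC=C1)(C1C=CC=C1)/C(C)=C/[C@H](C)[C@@H](O[Si](C)(C)C(C)(C)C)[C@@H](OC)C[C@H](C)[C@@H](O[Si](C)(C)C(C)(C)C)c1cc(O[Si](C(C)C)(C(C)C)C(C)C)cc(Br)c1 | intermediate (not isolated)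
24 | (E)-C8 alkenyl(methyl)zinc from 23 | C[Zn]/C(C)=C/[C@H](C)[C@@H](O[Si](C)(C)C(C)(C)C)[C@@H](OC)C[C@H](C)[C@@H](O[Si](C)(C)C(C)(C)C)c1cc(O[Si](C(C)C)(C(C)C)C(C)C)cc(Br)c1 | intermediate (not isolated)
25 | methyl (2E,6S,7S,8E,10S,11R,12S,14S,15R)-15-Ar-11,15-bis(TBSO)-7-hydroxy-6,12-dimethoxy-2,8,10,14-tetramethylpentadeca-2,8-dienoate | COC(=O)/C(C)=C/CC[C@H](OC)[C@@H](O)/C(C)=C/[C@H](C)[C@@H](O[Si](C)(C)C(C)(C)C)[C@@H](OC)C[C@H](C)[C@@H](O[Si](C)(C)C(C)(C)C)c1cc(O[Si](C(C)C)(C(C)C)C(C)C)cc(Br)c1 | intermediate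
26 | 7-O-TES ether of 25 | COC(=O)/C(C)=C/CC[C@H](OC)[C@@H](O[Si](CC)(CC)CC)/C(C)=C/[C@H](C)[C@@H](O[Si](C)(C)C(C)(C)C)[C@@H](OC)C[C@H](C)[C@@H](O[Si](C)(C)C(C)(C)C)c1cc(O[Si](C(C)C)(C(C)C)C(C)C)cc(Br)c1 | intermediate
27 | (2E,6S,7S,8E,10S,11R,12S,14S,15R)-15-Ar-11,15-bis(TBSO)-7-(TESO)-6,12-dimethoxy-2,8,10,14-tetramethylpentadeca-2,8-dienamide | NC(=O)/C(C)=C/CC[C@H](OC)[C@@H](O[Si](CC)(CC)CC)/C(C)=C/[C@H](C)[C@@H](O[Si](C)(C)C(C)(C)C)[C@@H](OC)C[C@H](C)[C@@H](O[Si](C)(C)C(C)(C)C)c1cc(O[Si](C(C)C)(C(C)C)C(C)C)cc(Br)c1 | intermediate (key-step precursor)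
28 | 19-membered macrolactam, 7-O-TES, 11,15-di-O-TBS, 18-O-TIPS | N1C(=O)/C(C)=C/CC[C@H](OC)[C@@H](O[Si](CC)(CC)CC)/C(C)=C/[C@H](C)[C@@H](O[Si](C)(C)C(C)(C)C)[C@@H](OC)C[C@H](C)[C@@H](O[Si](C)(C)C(C)(C)C)c2cc(O[Si](C(C)C)(C(C)C)C(C)C)cc1c2 | intermediate (key-step product)
29 | macrolactam with free 7-OH, 11,15-di-O-TBS, 18-O-TIPS | N1C(=O)/C(C)=C/CC[C@H](OC)[C@@H](O)/C(C)=C/[C@H](C)[C@@H](O[Si](C)(C)C(C)(C)C)[C@@H](OC)C[C@H](C)[C@@H](O[Si](C)(C)C(C)(C)C)c2cc(O[Si](C(C)C)(C(C)C)C(C)C)cc1c2 | intermediate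
30 | 7-O-(N-trichloroacetylcarbamoyl) macrolactam | N1C(=O)/C(C)=C/CC[C@H](OC)[C@@H](OC(=O)NC(=O)C(Cl)(Cl)Cl)/C(C)=C/[C@H](C)[C@@H](O[Si](C)(C)C(C)(C)C)[C@@H](OC)C[C@H](C)[C@@H](O[Si](C)(C)C(C)(C)C)c2cc(O[Si](C(C)C)(C(C)C)C(C)C)cc1c2 | intermediate (not isolated)
31 | 7-O-carbamoyl macrolactam, 11,15-di-O-TBS, 18-O-TIPS | N1C(=O)/C(C)=C/CC[C@H](OC)[C@@H](OC(N)=O)/C(C)=C/[C@H](C)[C@@H](O[Si](C)(C)C(C)(C)C)[C@@H](OC)C[C@H](C)[C@@H](O[Si](C)(C)C(C)(C)C)c2cc(O[Si](C(C)C)(C(C)C)C(C)C)cc1c2 | intermediate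
32 | CNP0309815.1: (2E,6S,7S,8E,10S,11R,12S,14S,15R) 19-membered lactam with 7-O-carbamate, free 11-, 15- and 18-OH, 6,12-dimethoxy and 2,8,10,14-tetramethyl groups | CO[C@H]1C[C@H](C)[C@@H](O)c2cc(O)cc(c2)NC(=O)/C(C)=C/CC[C@H](OC)[C@@H](OC(N)=O)/C(C)=C/[C@H](C)[C@H]1O | target

**Step count and risks**

Total: 25 steps. Longest linear sequence: 19 steps (steps 1–12, then 19–25); the eastern fragment takes 6 steps (13–18).

Step 22 (copper-catalysed ring closure). The risk is that intermolecular N-arylation to oligomers, or reduction of the C20–Br bond, outruns ring closure. The fallback closes the ring at the amide bond N–C1 instead and sets out from ester 26. Buchwald–Hartwig coupling with benzophenone imine (Pd(OAc)2, 2,2'-bis(diphenylphosphino)-1,1'-binaphthyl, Cs2CO3, toluene, 90 °C) would give the N-(diphenylmethylene)aniline ester F1. Hydroxylamine hydrochloride with NaOAc in MeOH would release the C20 aniline ester F2. Me3SnOH in 1,2-dichloroethane at 80 °C would hydrolyse the methyl ester to the seco amino acid F3 without touching the silyl ethers. Bis(2-oxo-3-oxazolidinyl)phosphinic chloride with i-Pr2NEt in toluene at high dilution would then lactamise F3, coming back to the route at macrolactam 28.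

Step 19 (fragment union). The risk is loss of chelation control, so that the alkenylzinc attacks the other carbonyl face and the C7 epimer forms, or incomplete regiocontrol in the hydrozirconation. The fallback sets out from 25 obtained as a C7 epimer mixture. Dess–Martin oxidation would give the C7 enone F4. A Corey–Bakshi–Shibata reduction with catecholborane and (S)-1-methyl-3,3-diphenyltetrahydro-1H,3H-pyrrolo[1,2-c][1,3,2]oxazaborole would then return 25 under reagent control. The alkenyl group is assumed to act as the larger ketone substituent, so hydride goes to the Re face of C7.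

Step 8 (asymmetric propenyl addition). The risk is modest catalyst control with this α-unbranched aldehyde and competing ethyl transfer from zinc. The fallback sets out from 11 obtained as a C12 epimer mixture. Dess–Martin oxidation would give the (E)-enone F5. Reduction with BH3·SMe2 and the (R)-enantiomer of the same oxazaborolidine, with propenyl as the large group and hydride to the Re face of C12, would return 11. The matched epoxidation of step 9 then removes residual epimer.

**Further compounds**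

F1 | step 22 | methyl ester 26 with Br replaced by N=CPh2 (N-(diphenylmethylene)aniline ester) | COC(=O)/C(C)=C/CC[C@H](OC)[C@@H](O[Si](CC)(CC)CC)/C(C)=C/[C@H](C)[C@@H](O[Si](C)(C)C(C)(C)C)[C@@H](OC)C[C@H](C)[C@@H](O[Si](C)(C)C(C)(C)C)c1cc(O[Si](C(C)C)(C(C)C)C(C)C)cc(N=C(c2ccccc2)c2ccccc2)c1
F2 | step 22 | C20 aniline methyl ester | COC(=O)/C(C)=C/CC[C@H](OC)[C@@H](O[Si](CC)(CC)CC)/C(C)=C/[C@H](C)[C@@H](O[Si](C)(C)C(C)(C)C)[C@@H](OC)C[C@H](C)[C@@H](O[Si](C)(C)C(C)(C)C)c1cc(O[Si](C(C)C)(C(C)C)C(C)C)cc(N)c1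
F3 | step 22 | seco amino acid (C1 carboxylic acid, C20 aniline) | OC(=O)/C(C)=C/CC[C@H](OC)[C@@H](O[Si](CC)(CC)CC)/C(C)=C/[C@H](C)[C@@H](O[Si](C)(C)C(C)(C)C)[C@@H](OC)C[C@H](C)[C@@H](O[Si](C)(C)C(C)(C)C)c1cc(O[Si](C(C)C)(C(C)C)C(C)C)cc(N)c1
F4 | step 19 | C7 enone (7-oxo analogue of 25) | COC(=O)/C(C)=C/CC[C@H](OC)C(=O)/C(C)=C/[C@H](C)[C@@H](O[Si](C)(C)C(C)(C)C)[C@@H](OC)C[C@H](C)[C@@H](O[Si](C)(C)C(C)(C)C)c1cc(O[Si](C(C)C)(C(C)C)C(C)C)cc(Br)c1
F5 | step 8 | (2E,6S,7R)-7-Ar-7-(TBSO)-6-methylhept-2-en-4-one | C/C=C/C(=O)C[C@H](C)[C@@H](O[Si](C)(C)C(C)(C)C)c1cc(O[Si](C(C)C)(C(C)C)C(C)C)cc(Br)c1
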